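**Retrosynthetic overview**

- The route rests on the 4H-pyran-4-one ring of unit 2 (O1''–C2''–C3''–C4''–C4a''–C8a''), fused to a phloroglucinol-type ring A whose C8'' carries the C3'–C8'' biaryl bond. This ring is assembled last from three pieces: an ortho-iodophenol (C4a''–I beside C8a''–OH), carbon monoxide (C4'') and 4-benzyloxyphenylacetylene (C2''–C3'' with its aryl ring).
- The iodophenol comes from a 2-aryl-5-methoxyresorcinol that is symmetric about the biaryl axis, so mono-iodination can give only one isomer. The methyl group on the future O5'' leaves the C8a'' hydroxyl as the only one next to the acyl group.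
- The resorcinol is attached by Suzuki coupling (C3'–C8'') of a 3'-bromoflavone with a bis(methoxymethyl)-protected arylboronic acid. The bromoflavone (unit 1) comes from Claisen–Schmidt condensation and I2/DMSO oxidative cyclisation; the boronic acid from directed ortho-metalation of protected 5-methoxyresorcinol.
- Ring order: pyranone of unit 1, then the biaryl bond, then the pyranone of unit 2. A final BCl3 dealkylation frees five hydroxyls and keeps the 4'-methyl ether.

Key step: step 8

Remark: the target has no stereocentre and the given structure assigns no configuration to the C3'–C8'' axis, so no stereocontrol is planned; compounds 1, 2, 6 and 14 are taken as purchasable.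

**Route**

Step 1
Reactants: 1 1-[2-hydroxy-4,6-bis(benzyloxy)phenyl]ethanone; 2 3-bromo-4-methoxybenzaldehyde
Product: 3 (E)-1-[2,4-bis(benzyloxy)-6-hydroxyphenyl]-3-(3-bromo-4-methoxyphenyl)prop-2-en-1-one
Conditions: KOH (50% aq.), EtOH/THF, rt
Reagents that add atoms: none
Why: Claisen–Schmidt aldol condensation, in which the ketone enolate adds to the non-enolisable aldehyde and E1cB loss of water gives the conjugated enone in the thermodynamically favoured E geometry, the aryl bromide and benzyl ethers being inert to alkali.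

Step 2
Reactants: 3 (E)-1-[2,4-bis(benzyloxy)-6-hydroxyphenyl]-3-(3-bromo-4-methoxyphenyl)prop-2-en-1-one
Product: 5 5,7-bis(benzyloxy)-2-(3-bromo-4-methoxyphenyl)chromen-4-one, via racemic flavanone 4 (not isolated)
Conditions: I2 (10 mol%), DMSO, 130 °C
Reagents that add atoms: none
Why: Iodine-catalysed oxidative cyclisation of a 2'-hydroxychalcone, in which oxa-Michael closure to the flavanone, α-iodination and loss of HI give the chromen-4-one while DMSO reoxidises HI to I2, so the peri benzyl ether never meets stoichiometric acid.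

Step 3
Reactants: 6 5-methoxyresorcinol
Product: 7 1-methoxy-3,5-bis(methoxymethoxy)benzene
Conditions: MOMCl, iPr2NEt, CH2Cl2, 0 °C → rt
Reagents that add atoms: chloromethyl methyl ether, COCCl
Why: Double O-alkylation of the phenols with an α-chloro ether under amine base gives the bis-acetal, which protects the resorcinol and supplies two chelating directing groups for the metalation.

Step 4
Reactants: 7 1-methoxy-3,5-bis(methoxymethoxy)benzene
Product: 10 [4-methoxy-2,6-bis(methoxymethoxy)phenyl]boronic acid, via aryllithium 8 (not isolated), via lithium aryl(triisopropoxy)borate 9 (not isolated)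
Conditions: n-BuLi, THF, 0 °C; B(OiPr)3, −78 °C → rt; sat. aq. NH4Cl
Reagents that add atoms: triisopropyl borate, CC(C)OB(OC(C)C)OC(C)C; water, O
Why: Directed ortho-metalation, in which the ring position flanked by both methoxymethoxy groups is the most acidic and doubly chelated site and is lithiated in preference to the positions next to the methoxy group, followed by borate trapping and mild hydrolysis that leaves the acetals intact.

Step 5
Reactants: 5 5,7-bis(benzyloxy)-2-(3-bromo-4-methoxyphenyl)chromen-4-one; 10 [4-methoxy-2,6-bis(methoxymethoxy)phenyl]boronic acid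
Product: 11 5,7-bis(benzyloxy)-2-{4-methoxy-3-[4-methoxy-2,6-bis(methoxymethoxy)phenyl]phenyl}chromen-4-one
Conditions: 10 (2 equiv), Pd(OAc)2 (5 mol%), SPhos (10 mol%), K3PO4, toluene/H2O, 90 °C
Reagents that add atoms: none
Why: Suzuki–Miyaura coupling forming the C3'–C8'' bond, in which the bulky electron-rich biarylphosphine makes transmetalation and reductive elimination at the tri-ortho-substituted junction fast enough to compete with protodeboronation of the 2,6-dialkoxyarylboronic acid, which is used in excess.

Step 6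
Reactants: 11 5,7-bis(benzyloxy)-2-{4-methoxy-3-[4-methoxy-2,6-bis(methoxymethoxy)phenyl]phenyl}chromen-4-one
Product: 12 5,7-bis(benzyloxy)-2-[3-(2,6-dihydroxy-4-methoxyphenyl)-4-methoxyphenyl]chromen-4-one
Conditions: 3 M aq. HCl, MeOH/THF, 45 °C
Reagents that add atoms: none
Why: Acid-catalysed solvolysis of the two methoxymethyl acetals through oxocarbenium ions trapped by methanol frees the symmetric resorcinol, while the aryl benzyl and methyl ethers and the chromenone tolerate dilute acid at this temperature.

Step 7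
Reactants: 12 5,7-bis(benzyloxy)-2-[3-(2,6-dihydroxy-4-methoxyphenyl)-4-methoxyphenyl]chromen-4-one
Product: 13 5,7-bis(benzyloxy)-2-[3-(2,6-dihydroxy-3-iodo-4-methoxyphenyl)-4-methoxyphenyl]chromen-4-one
Conditions: NIS (1.0 equiv, slow addition), DMF, −20 °C, dark
Reagents that add atoms: N-iodosuccinimide, O=C1CCC(=O)N1I
Why: Electrophilic aromatic iodination, in which the two open positions of the phloroglucinol-type ring are equivalent by symmetry (each ortho to OH and OMe, para to the other OH) and far more nucleophilic than the benzylated, carbonyl-deactivated ring A of unit 1, so one equivalent of reagent at low temperature should give a single mono-iodide.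

Step 8
Reactants: 13 5,7-bis(benzyloxy)-2-[3-(2,6-dihydroxy-3-iodo-4-methoxyphenyl)-4-methoxyphenyl]chromen-4-one; 14 1-(benzyloxy)-4-ethynylbenzene; 15 carbon monoxide
Product: 18 7''-hydroxy-5''-O-methyl-5,7,4'''-tri-O-benzylbilobetin (5,7-bis(benzyloxy)-2-{3-[2-(4-benzyloxyphenyl)-7-hydroxy-5-methoxy-4-oxochromen-8-yl]-4-methoxyphenyl}chromen-4-one), via hydroxyaryl ynone 16 (not isolated), via diethylamino enone 17 (not isolated)
Conditions: 14 (1.5 equiv), PdCl2(PPh3)2 (5 mol%), CO (20 atm), Et2NH, 120 °C, autoclave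
Reagents that add atoms: none
Why: PdCl2(PPh3)2 is reduced in the amine to zerovalent palladium, which inserts into the C4a''–I bond of 13; CO insertion gives the aroylpalladium iodide, and amine-assisted transfer of the acetylide of 14 with reductive elimination gives ynone 16 (C4a''–C4'' and C4''–C3''). Diethylamine then adds to the ynone to give the β-amino enone 17, and the C8a'' hydroxyl displaces the amine at C2'' (O1''–C2''), a 6-endo addition–elimination that closes the pyranone of unit 2. The closest known reaction is the palladium-catalysed carbonylative annulation of 2-iodophenols with terminal arylacetylenes to flavones in a secondary amine under CO pressure. No stereocentre is formed. The step needs carbonylation ahead of direct alkynylation (which would lead to a 2-arylbenzofuran), secured by the CO pressure, and 6-endo rather than 5-exo (aurone) closure, secured by the enaminone pathway in diethylamine. The site of closure is fixed by the substrate, since O5'' is methylated, the 7''-hydroxyl is para to the acyl group, and only the C8a'' hydroxyl is ortho to it; the finished flavone of unit 1 and the benzyl ethers are inert.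

Step 9
Reactants: 18 7''-hydroxy-5''-O-methyl-5,7,4'''-tri-O-benzylbilobetin
Product: 19 bilobetin (4'-O-methylamentoflavone)
Conditions: BCl3 (1 M in CH2Cl2, excess), pentamethylbenzene, CH2Cl2, −78 → 0 °C; H2O
Reagents that add atoms: none
Why: Lewis-acid ether cleavage, in which BCl3 removes the three benzyl groups (the benzyl cations being captured by pentamethylbenzene) and, through a six-membered boron chelate with the C4'' carbonyl, the peri 5''-methyl ether, whereas the non-chelated 4'-methyl ether para to the electron-poor pyranone is not activated and should persist.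

**Compound list**

1 | 1-[2-hydroxy-4,6-bis(benzyloxy)phenyl]ethanone | CC(=O)c1c(O)cc(OCc2ccccc2)cc1OCc1ccccc1 | starting material
2 | 3-bromo-4-methoxybenzaldehyde | COc1ccc(C=O)cc1Br | starting material
3 | (E)-1-[2,4-bis(benzyloxy)-6-hydroxyphenyl]-3-(3-bromo-4-methoxyphenyl)prop-2-en-1-one | COc1ccc(/C=C/C(=O)c2c(O)cc(OCc3ccccc3)cc2OCc2ccccc2)cc1Br | intermediate
4 | racemic 5,7-bis(benzyloxy)-2-(3-bromo-4-methoxyphenyl)chroman-4-one | COc1ccc(C2CC(=O)c3c(OCc4ccccc4)cc(OCc4ccccc4)cc3O2)cc1Br | intermediate
5 | 5,7-bis(benzyloxy)-2-(3-bromo-4-methoxyphenyl)chromen-4-one | COc1ccc(-c2cc(=O)c3c(OCc4ccccc4)cc(OCc4ccccc4)cc3o2)cc1Br | intermediate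
6 | 5-methoxyresorcinol | COc1cc(O)cc(O)c1 | starting material
7 | 1-methoxy-3,5-bis(methoxymethoxy)benzene | COCOc1cc(OC)cc(OCOC)c1 | intermediate
8 | [4-methoxy-2,6-bis(methoxymethoxy)phenyl]lithium | [Li]c1c(OCOC)cc(OC)cc1OCOC | intermediate
9 | lithium [4-methoxy-2,6-bis(methoxymethoxy)phenyl]tri(propan-2-yloxy)borate | [Li+].COCOc1cc(OC)cc(OCOC)c1[B-](OC(C)C)(OC(C)C)OC(C)C | intermediate
10 | [4-methoxy-2,6-bis(methoxymethoxy)phenyl]boronic acid | COCOc1cc(OC)cc(OCOC)c1B(O)O | intermediate
11 | 5,7-bis(benzyloxy)-2-{4-methoxy-3-[4-methoxy-2,6-bis(methoxymethoxy)phenyl]phenyl}chromen-4-one | COCOc1cc(OC)cc(OCOC)c1-c1cc(-c2cc(=O)c3c(OCc4ccccc4)cc(OCc4ccccc4)cc3o2)ccc1OC | intermediate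
12 | 5,7-bis(benzyloxy)-2-[3-(2,6-dihydroxy-4-methoxyphenyl)-4-methoxyphenyl]chromen-4-one | COc1cc(O)c(-c2cc(-c3cc(=O)c4c(OCc5ccccc5)cc(OCc5ccccc5)cc4o3)ccc2OC)c(O)c1 | intermediate
13 | 5,7-bis(benzyloxy)-2-[3-(2,6-dihydroxy-3-iodo-4-methoxyphenyl)-4-methoxyphenyl]chromen-4-one | COc1ccc(-c2cc(=O)c3c(OCc4ccccc4)cc(OCc4ccccc4)cc3o2)cc1-c1c(O)cc(OC)c(I)c1O | intermediate
14 | 1-(benzyloxy)-4-ethynylbenzene | C#Cc1ccc(OCc2ccccc2)cc1 | starting material
15 | carbon monoxide | [C-]#[O+] | starting material
16 | 5,7-bis(benzyloxy)-2-{3-[3-(3-[4-(benzyloxy)phenyl]prop-2-ynoyl)-2,6-dihydroxy-4-methoxyphenyl]-4-methoxyphenyl}chromen-4-one | COc1ccc(-c2cc(=O)c3c(OCc4ccccc4)cc(OCc4ccccc4)cc3o2)cc1-c1c(O)cc(OC)c(C(=O)C#Cc2ccc(OCc3ccccc3)cc2)c1O | intermediate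
17 | 5,7-bis(benzyloxy)-2-{3-[3-(3-[4-(benzyloxy)phenyl]-3-(diethylamino)prop-2-enoyl)-2,6-dihydroxy-4-methoxyphenyl]-4-methoxyphenyl}chromen-4-one (alkene geometry not defined) | COc1ccc(-c2cc(=O)c3c(OCc4ccccc4)cc(OCc4ccccc4)cc3o2)cc1-c1c(O)cc(OC)c(C(=O)C=C(N(CC)CC)c2ccc(OCc3ccccc3)cc2)c1O | intermediate
18 | 7''-hydroxy-5''-O-methyl-5,7,4'''-tri-O-benzylbilobetin | COc1ccc(-c2cc(=O)c3c(OCc4ccccc4)cc(OCc4ccccc4)cc3o2)cc1-c1c(O)cc(OC)c2c(=O)cc(-c3ccc(OCc4ccccc4)cc3)oc12 | intermediate
19 | bilobetin | COc1ccc(-c2cc(=O)c3c(O)cc(O)cc3o2)cc1-c1c(O)cc(O)c2c(=O)cc(-c3ccc(O)cc3)oc12 | target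

**Summary**

Total step count: 9. Longest linear sequence: 7 steps (steps 1, 2, 5, 6, 7, 8, 9; the branch through steps 3 and 4 is equally long).

**Steps most likely to fail**

1. Step 8. The arylpalladium intermediate may couple with the alkyne before CO inserts, giving the non-carbonylated alkynylphenol and its benzofuran. The aroylpalladium species may instead be captured by diethylamine or a phenoxide, or the ynone may close in the 5-exo sense. The fallback sets out from 13 and builds the same ring by acetyl chemistry. Stille coupling with tributyl(1-ethoxyvinyl)stannane (PdCl2(PPh3)2, dioxane, 90 °C) should give the 1-ethoxyvinyl arene F1, and dilute HCl on work-up should hydrolyse it to the methyl ketone F2. Claisen–Schmidt condensation of F2 with 4-(benzyloxy)benzaldehyde (concentrated KOH, EtOH/THF, rt) should give the E chalcone F3. Catalytic I2 in DMSO at 130 °C should then close and dehydrogenate it through the flavanone F4, coming back to the route at 18. Only the hydroxyl ortho to the acyl group can close, so the regiochemistry is the same.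

2. Step 5. Protodeboronation of the 2,6-dialkoxyarylboronic acid may outpace transmetalation at the crowded tri-ortho-substituted junction. The fallback reverses the polarity of the coupling and sets out from 5 and 7. Miyaura borylation of 5 (bis(pinacolato)diboron, PdCl2(dppf), KOAc, dioxane, 90 °C) should give the flavone 3'-pinacol boronate F5, which is not prone to protodeboronation. Lithiation of 7 as in step 4 (through 8) and quenching with I2 should give 2-iodo-5-methoxy-1,3-bis(methoxymethoxy)benzene F6. Suzuki coupling of F5 with F6 (Pd(OAc)2, SPhos, K3PO4, toluene/H2O, 90 °C) comes back to the route at 11.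

3. Step 9. The time and temperature needed to cleave the chelated 5''-methyl ether may also erode the 4'-methyl ether, or benzyl cations may be transferred to the electron-rich rings A. The fallback sets out from 18 and separates the two tasks. Hydrogenolysis (H2, 1 atm, palladium on carbon, THF/MeOH, rt) should remove the three benzyl groups without acid and give 5''-O-methylbilobetin F7. Chelation-controlled demethylation of only the peri methyl ether with AlCl3 in MeCN (rt to gentle warming) then reaches the target 19.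

Further compounds
F1 | step 8 | 5,7-bis(benzyloxy)-2-{3-[3-(1-ethoxyvinyl)-2,6-dihydroxy-4-methoxyphenyl]-4-methoxyphenyl}chromen-4-one | COc1ccc(-c2cc(=O)c3c(OCc4ccccc4)cc(OCc4ccccc4)cc3o2)cc1-c1c(O)cc(OC)c(C(=C)OCC)c1O
F2 | step 8 | 2-[3-(3-acetyl-2,6-dihydroxy-4-methoxyphenyl)-4-methoxyphenyl]-5,7-bis(benzyloxy)chromen-4-one | COc1ccc(-c2cc(=O)c3c(OCc4ccccc4)cc(OCc4ccccc4)cc3o2)cc1-c1c(O)cc(OC)c(C(C)=O)c1O
F3 | step 8 | 5,7-bis(benzyloxy)-2-{3-[3-((E)-3-[4-(benzyloxy)phenyl]prop-2-enoyl)-2,6-dihydroxy-4-methoxyphenyl]-4-methoxyphenyl}chromen-4-one | COc1ccc(-c2cc(=O)c3c(OCc4ccccc4)cc(OCc4ccccc4)cc3o2)cc1-c1c(O)cc(OC)c(C(=O)/C=C/c2ccc(OCc3ccccc3)cc2)c1O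
F4 | step 8 | racemic 5,7-bis(benzyloxy)-2-{3-[2-(4-benzyloxyphenyl)-7-hydroxy-5-methoxy-4-oxochroman-8-yl]-4-methoxyphenyl}chromen-4-one | COc1ccc(-c2cc(=O)c3c(OCc4ccccc4)cc(OCc4ccccc4)cc3o2)cc1-c1c(O)cc(OC)c2c1OC(c1ccc(OCc3ccccc3)cc1)CC2=O
F5 | step 5 | 5,7-bis(benzyloxy)-2-[4-methoxy-3-(4,4,5,5-tetramethyl-1,3,2-dioxaborolan-2-yl)phenyl]chromen-4-one | COc1ccc(-c2cc(=O)c3c(OCc4ccccc4)cc(OCc4ccccc4)cc3o2)cc1B1OC(C)(C)C(C)(C)O1
F6 | step 5 | 2-iodo-5-methoxy-1,3-bis(methoxymethoxy)benzene | COCOc1cc(OC)cc(OCOC)c1I
F7 | step 9 | 5''-O-methylbilobetin | COc1ccc(-c2cc(=O)c3c(O)cc(O)cc3o2)cc1-c1c(O)cc(OC)c2c(=O)cc(-c3ccc(O)cc3)oc12
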